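The data are calculated on assumed constants; noise was put on by code.

Keep the books on what is left of the substrate, not on what has been made. The substrate is the limiting reagent: the noon run holds 1.00 M of it against 1.10 M of coupling partner.

| flask | substrate | coupling partner | free catalyst | product | time |
|---|---|---|---|---|---|
| noon | 1.00 M | 1.10 M | 0.0200 M |  |  |
| spring | 0.400 M | 0.500 M | 0.0200 M |  |  |
| winter | 1.00 M | 1.10 M | 0.0200 M | 0.500 M |  |
| dawn | 1.00 M | 1.10 M | 0.0400 M |  |  |
| summer | 1.00 M | 1.10 M | 0.0200 M |  | 100 min |

- noon run (time / min: [product] / M): 1.9: 0.062; 5.9: 0.166; 11: 0.287; 18: 0.422; 25: 0.529; 34: 0.638
- spring run (time / min: [product] / M): 1.9: 0.021; 5.9: 0.064; 11: 0.105; 18: 0.154; 25: 0.195; 34: 0.241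
- winter run (time / min: [product] / M): 1.9: 0.561; 5.9: 0.672; 11: 0.783; 18: 0.924; 25: 1.035; 34: 1.140
- dawn run (time / min: [product] / M): 1.9: 0.125; 5.9: 0.346; 11: 0.548; 18: 0.711; 25: 0.809; 34: 0.882

(each reading ± 0.003 M)

- Overall: substrate + coupling partner -> product, with free catalyst as catalyst.
- Constant volume, constant temperature.
- A reading of a species includes what of it is bound.
- An order is taken over about fifteen percent of the charge, up and down.

1. reaction order in [free catalyst] at the outset, round the charge of the noon run, defined at two percent of the substrate turned into product
2. the spring run starts with 0.600 M less of substrate and of coupling partner than the noon run, and with no product. Compared where both hold the same amount of substrate, once fifteen percent of what the spring run was charged with has turned into product, is the spring run faster, slower or alike (within a tenth)?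
3. product in the summer run at 100 min, as a share of the substrate charged

The ledger below is my own reckoning. The summer run has the charge of the noon run, so the noon readings serve as its opening entries. The first entry is product: by 34 min the noon run has made 0.638 M, so 0.362 M of substrate stays on the books. Product needs no account of its own, as the winter run shows. Charged with 0.500 M of product, it has made 0.424 M more by 18 min, and the noon run has made 0.422 M by then.

The second entry is the stretch still to come. Between 25 min and 34 min the substrate left in the noon run falls from 0.471 M to 0.362 M. Dividing the logarithm of that ratio by the time between the two readings gives the tail constant of the fraction left, 0.0292 min⁻¹. Held unchanged for the remaining 66.0 min, it leaves 0.0525 M of substrate in the summer run at 100 min. On that reckoning the books close with 94.7% of the charge as product and 0.153 M of coupling partner still present, bound forms counted.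

The forecast puts the summer run at 93.5%, between 91% and 95.5%, which is less than my figure. It lets the constant sag to about 0.025 per minute. It gives a catalyst order of 1.2, between 1.05 and 1.35, and it calls the spring run alike. Reading the dawn run, it holds that “the catalyst effect weakens as partner runs low”.

The flask gives 92.7% for the summer run, a catalyst order of 1.3, and alike for the spring run.

    2 free catalyst ⇌ catalyst dimer, settled at all times (321.0 L mol⁻¹)
    catalyst dimer + substrate + coupling partner → product + catalyst dimer (26.28 L² mol⁻² min⁻¹)
    substrate + coupling partner ⇌ idle substrate-reagent adduct, settled at all times (2.560 L mol⁻¹)
    free catalyst + substrate ⇌ idle catalyst-substrate complex, settled at all times (3.120 L mol⁻¹)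

At the point compared, with the same substrate in both, the spring run goes at 1.0 times the rate of the noon run. The summer run keeps 0.0728 M of substrate at 100 min, bound forms counted, so from the noon reading at 34 min onward its constant averages 0.0243 min⁻¹, less than the tail constant of 0.0292 min⁻¹. Held from the start of the spring run, the tail constant puts half of the charge at 23.7 min, and the spring run takes 25.5 min.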